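| setting | winter | summer | flask |
|---|---|---|---|
| solid substrate | 0.020 M | 0.010 M | 0.020 M |
| remark | the very flask that is asked about, followed so far | run made earlier |  |
| time |  |  | 6.0 h |

winter run (percent of the solid substrate charged)

| time / min | target / % | solid substrate / % |
|---|---|---|
| 4.00 | 0.2 | 98.4 |
| 12.0 | 0 | 95.9 |
| 20.0 | 0.3 | 93.8 |
| 30.0 | 0 | 90.7 |
| 40.0 | 0 | 87.7 |
| 60.0 | 0 | 82.6 |
| 80.0 | 0.3 | 77.7 |

summer run (percent of the solid substrate charged)

| time / h | target / % | solid substrate / % |
|---|---|---|
| 0.250 | 0 | 90.3 |
| 0.667 | 0 | 75.8 |
| 1.33 | 0 | 54.6 |
| 2.00 | 1.1 | 36.8 |
| 2.50 | 1.0 | 25.5 |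
| 3.00 | 1.7 | 14.2 |
| 4.00 | 4.0 | 0.5 |

(scatter of a reading: 0.3 percentage points)

- a species is counted by the solid substrate in it: one idle adduct counts as two
- amounts and yields of target count idle adduct too
- given per volume of solution although it is solid: solid substrate
- what may be going on: target <-> isomer of the product; solid substrate <-> starting material; starting material + target <-> idle adduct; starting material <-> intermediate; intermediate <-> target
- at the start none of the solid substrate is in solution
- in an amount of target, one idle adduct counts as one target

- the target in the flask at 6.0 h, as a percentage of the solid substrate charged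
- the solid substrate in the flask at 6.0 h, as a percentage of the solid substrate charged (only what is still solid)

The reckoning is kept in fractions of the winter flask's charge, with the summer run read as a preview of that flask. The summer charge is half of the winter one, yet by 80.0 min the winter flask has dissolved 22.3 % of its charge and the summer run 22.7 % of that same charge. By 3.00 h the summer run, still holding 14.2 % of its own charge as solid, has dissolved 42.9 % of the winter charge, so the last 3.00 h remain as a correction; the reading at 4.00 h is not used for the preview, since the solid substrate of the summer run is down to 0.5 % there. That correction uses the late dissolving rate, the solid passing into solution per hour in the summer run while solid is clearly left, read between 2.00 h and 3.00 h as 0.00226 M h⁻¹. Held constant, it adds 33.9 % and leaves 23.2 % as solid substrate at 6.0 h; the weak link is that constancy beyond the reading at 3.00 h.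

The forecast, reading the dissolving as “a film-type approach to saturation”, commits to 37 % solid substrate, 14 percentage points above this reckoning, and to 5.8 % target, a figure this reckoning does not address.

The flask gives 30.4 % solid substrate and 3.62 % target, so the forecast's target is within its margin and its solid substrate is 6.6 points too high.

    target ⇌ isomer of the product (K = 3.90, k = 0.0580 min⁻¹)
    solid substrate ⇌ starting material, rate k2*(cs2 - [starting material]) while solid is left; crystals form when [starting material] > cs2 (solubility = 15.0 mM, k = 0.00440 min⁻¹)
    starting material + target ⇌ idle adduct, settled at all times (K = 19.0 L mol⁻¹)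
    starting material ⇌ intermediate (K = 3.00, k = 0.00220 min⁻¹)
    intermediate ⇌ target (K = 1.70, k = 0.00740 min⁻¹)

The weak link gives way: between 3.00 h and 6.00 h the solid substrate in the flask falls from 57.1 % to 30.4 %, which is 0.00178 M h⁻¹ on average, less than the late dissolving rate, and the dissolving rate of the scheme in the flask goes down from 0.00212 M h⁻¹ at 3.00 h to 0.00154 M h⁻¹ at 6.00 h, so the flask holds more solid substrate than the reckoned 23.2 %. For the neighbour charged with 0.050 M, the late dissolving rate, used in the same way, leaves 69.3 % solid substrate; the computed result is 72.2 %.

All runs are simulated for an exercise; scatter was added.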